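(The numbers were drawn at random within sensible limits; the result is computed.)

Beside zeta, where reagent is charged in excess, beta and theta are the same recipe with less reagent, and you want to know what that costs in substrate reacted.

in all of them: substrate 42 mM; initiator 1 mol%; time 6.0 min
- zeta: reagent 1.20 equiv
- beta: reagent 0.700 equiv
- theta: reagent 0.910 equiv

    substrate + second chain carrier → by-product + first chain carrier (k1 = 3.26 × 10⁵ /M/s)
    substrate + initiating radical → capped initiator + first chain carrier (k2 = 5.67 × 10⁶ /M/s)
    reagent + by-product ⇌ idle adduct, settled at all times (K3 = 1010 /M)
    target → over-reaction product (k4 = 0.0267 /s)
    reagent + first chain carrier → target + second chain carrier (k5 = 1.15 × 10⁷ /M/s)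
    2 first chain carrier → ended chains (k6 = 4 × 10⁸ /M/s)
    initiator → 2 initiating radical (k7 = 0.0271 /s)

- percentages count the substrate that a species holds: one ended chains counts as two
- by-product is meant together with its idle adduct
- where a step has two of a species, its rate is k times that concentration squared, and two are used at each turn
- run time (zeta): 6.0 min

- part of the substrate that has reacted at the end, zeta
- part of the substrate that has reacted at the end, beta
- part of the substrate that has reacted at the end, theta
- what raising the equivalents of reagent from its lowest to its highest value here does to the part of the substrate that has reacted (changes below 5 percentage points count as none) (it rises / it falls / no change)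

Run it in slow motion, as I reckon it. In the first instants initiator breaks with a half-life of 0.43 min, so the run holds 14.1 half-lives and yields 0.840 mM of initiating radical. While substrate lasts, a radical meets it far faster than initiator breaks, so in beta and theta, where I reckon that reagent gives out first, each radical caps one substrate and spends no reagent. Then the chain turns: first chain carrier takes one reagent, second chain carrier takes one substrate. Substrate consumed in beta and theta is therefore one per reagent plus one per radical. For beta, 0.700 equiv plus two times 1 mol% gives 72.0 %; call this C, the reagent equivalents plus two times the initiator fraction, as a share of substrate. Theta gives 93.0 %. Zeta's sum, 122 %, passes the whole charge, so substrate is the limiting reagent in zeta and reagent is in beta and theta.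

In the middle of beta, the binding constant times starting reagent is 30, so by-product goes into idle adduct and free reagent falls fast. But the adduct stays at balance, so its reagent returns and C counts it.

Near the end, is there time? Setting making equal to ending gives X, the first chain carrier, as the root of initiator breakdown over the ending constant. X decays with initiator. Integrating the reagent constant times X in closed form gives R = 143, the e-foldings available to free reagent. With by-product near 29.4 mM, one part in 30.7 of beta's remaining reagent is free, which cuts R to 4.66 and leaves about 0.943 % of it. So I commit to C for beta and theta, and to the whole charge for zeta. Target meanwhile passes to over-reaction product with a half-life of 0.43 min, which spends no substrate.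

The forecast gives 100 % for zeta, 71.9 % for beta and 92.5 % for theta, with the trend: it rises. Its ground for the middle of the run is that “free reagent collapses near half conversion, but the adduct keeps releasing it”. Its beta and my C for beta differ by 0.1 percentage points.

The simulation gives 100 % for zeta, 71.9 % for beta and 92.5 % for theta; across the reagent range, it rises, by 28 points. The result for beta and its C differ by 0.10 points, and 0.0577 mM of idle adduct stands at the end of beta. A neighbour of beta charged with 4 mol% of initiator takes the same reckoning: 0.700 equiv plus two times that loading gives C = 78.0 %. That flask reaches 78.0 %, its capped initiator is 3.36 mM against 0.840 mM in beta, and its over-reaction product stands at 70.0 %.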